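Time looks plentiful here. In ash, 1.0 h is 30.5 forward half-lives (2.0 min, way back not counted) of starting material reacting with reagent, while the half-life of target against starting material, 2.5 h, is longer than the run.

    starting material + reagent ⇌ target (K1 = 21 M⁻¹, k1 = 0.042 M⁻¹ s⁻¹)
    second substrate + reagent ⇌ second product (K2 = 11 M⁻¹, k2 = 0.0021 M⁻¹ s⁻¹)
    starting material → decomposition product (k3 = 5.1 × 10⁻⁶ s⁻¹)
    starting material + target → side product (k4 = 5.6 × 10⁻⁴ M⁻¹ s⁻¹)

the same everywhere: reagent 0.140 M; time 1.0 h

|  | starting material | second substrate | remark |
|---|---|---|---|
| larch | 0.14 M | 0.0700 M (fed, over 40 min) | all else is in the flask from the start; the feed brings no volume worth counting |
| cedar | 0.14 M (fed, over 4.0 min) | 0.0700 M | all else is in the flask from the start; the feed brings no volume worth counting |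
| ash | 0.14 M | 0.0700 M | everything together at the start |
| maple | 0.14 M (fed, over 40 min) | 0.0700 M | all else is in the flask from the start; the feed brings no volume worth counting |

- percentages count the starting material that a species holds: one side product counts as two
- run time (larch): 1.0 h

1. the flask that comes out highest in share of target in target plus side product, or "all alike" when all lie within 1.5 percentage points (larch / cedar / ash / maple / all alike)
2. share of target in target plus side product at the end, larch
3. share of target in target plus side product at the end, cedar
4. share of target in target plus side product at the end, ash
5. share of target in target plus side product at the end, maple

Yet starting material does not disappear in those many half-lives, and side product does not stay negligible. The fast step is reversible. With equal charges and second substrate set aside, target divided by the square of the free level must equal 21 M⁻¹, which gives 0.0788 M of target beside 0.0612 M each of starting material and reagent. The two partners of the slow step therefore stand together at high levels. Their meeting consumes the charge at 0.139 h⁻¹, double counting included: this fraction of the charge passing into side product per hour at these levels is the wear rate w.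

Side product is then w times the contact time, the time the pair stands at full level. Target is taken as its equilibrium share less side product. In ash, contact lasts 1.0 h, so side product reaches 13.9% and the share 75.3%; larch, with starting material present from the start, reckons alike. During a feed of starting material, both partners grow roughly with what has entered, so their product averages a third of its full value. Contact is then 57.3 min in cedar, giving a share of 76.4%. In maple it is 33.3 min, giving side product 7.72% and a share of 86.3%.

The forecast gives larch 80%, cedar 80.5%, ash 80% and maple 85% and chooses maple, holding that the slow feed “keeps that product small for most of the run”; its figure for ash stands higher than this reckoning's.

The simulation gives larch 79.3%, cedar 79.4%, ash 78.9% and maple 86.6%, so maple leads. Side product read at 1.00 h and divided by contact time gives 0.121 h⁻¹ in ash and 0.129 h⁻¹ in maple, both readings below w. Without the falling back of target, maple's lead over ash shrinks from 7.8 percentage points to 0.43 points, the largest single effect tested, though not proven the main reason. With 0.084 M of reagent and second substrate again set aside, the neighbour of maple has 0.0541 M of target at equilibrium and w = 0.134 h⁻¹, less than the 0.139 h⁻¹ above, so the same contact time predicts a share of 80.7%. The simulation gives 82.5%.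

(The constants are those of an exercise; the rest is arithmetic.)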